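**Retrosynthetic overview**

- The strategy rests on ring A, a resorcylate with the carboxyl at C1, hydroxyls at C2 and C4 and the 8-hydroxyundecyl chain at C6, whose C1 carboxyl is esterified by a hindered secondary (R)-carbinol. This is the pattern of a linear 3,5,7-trioxo ester folded by a C2–C7 aldol.
- The ester C–O bond and the arene bond C1–C6 of ring A are both cut back to diketo-dioxinone 12 (a masked acylketene) and alcohol 18 (fragment B). Ring B is bought as aryl bromide 16, so ring A is the only ring formed, in step 10.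
- Compound 12 comes from the dianion of keto-dioxinone 10 and Weinreb amide 8. Both 8 and 18 come from (R)-1,2-epoxypentane by CuI-catalysed Grignard opening, and the aryl–alkyl bond of 18 comes from a B-alkyl Suzuki coupling.
- Hydrogenolysis of the three benzyl ethers ends the route.

Key step: step 10

Assumption: 1,3-bis(benzyloxy)-5-bromobenzene (16) is treated as a purchasable building block; it is otherwise one Williamson benzylation from 5-bromoresorcinol.

**Route**

Step 1
Reactants: 1 (R)-1,2-epoxypentane; 2 8-bromooct-1-ene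
Product: 4 (4R)-tridec-12-en-4-ol, via oct-7-enylmagnesium bromide 3 (not isolated)
Conditions: 2, Mg, THF, rt to 40 °C; then CuI (10 mol%), 1, THF, −30 °C to 0 °C; H2O/aq NH4Cl
Reagents that add atoms: none
Why: Copper-catalysed Grignard opening of a monosubstituted epoxide should proceed by SN2 attack at the unsubstituted CH2, so the C–O bond at the stereocentre is never broken and the (R) configuration of 1 becomes C4 of 4 unchanged.

Step 2
Reactants: 4 (4R)-tridec-12-en-4-ol
Product: 5 (4R)-4-(benzyloxy)tridec-12-ene
Conditions: NaH, BnBr, n-Bu4NI (cat.), THF/DMF, 0 °C to rt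
Reagents that add atoms: benzyl bromide, BrCc1ccccc1
Why: Williamson etherification of the sodium alkoxide alkylates at oxygen only, so the carbinol configuration is retained and the terminal alkene is untouched.

Step 3
Reactants: 5 (4R)-4-(benzyloxy)tridec-12-ene
Product: 6 (9R)-9-(benzyloxy)dodecanal
Conditions: O3, CH2Cl2, −78 °C (Sudan red 7B as end-point indicator); then PPh3, −78 °C to rt
Reagents that add atoms: ozone, [O-][O+]=O
Why: Ozonolysis with reductive work-up should cleave the terminal alkene much faster than ozone attacks the benzyl ether, and the dye end point stops the gas flow before over-oxidation.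

Step 4
Reactants: 6 (9R)-9-(benzyloxy)dodecanal
Product: 7 (9R)-9-(benzyloxy)dodecanoic acid
Conditions: NaClO2, NaH2PO4, 2-methyl-2-butene, t-BuOH/H2O, rt
Reagents that add atoms: sodium chlorite, [Na+].[O-]Cl=O
Why: Pinnick oxidation converts the aldehyde into the acid under buffered conditions, with 2-methyl-2-butene scavenging HOCl so that the benzyl ether and the remote stereocentre are not affected.

Step 5
Reactants: 7 (9R)-9-(benzyloxy)dodecanoic acid
Product: 8 (9R)-9-(benzyloxy)-N-methoxy-N-methyldodecanamide
Conditions: 1,1'-carbonyldiimidazole, CH2Cl2, rt; then MeNH(OMe)·HCl, rt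
Reagents that add atoms: N,O-dimethylhydroxylamine hydrochloride, CNOC.Cl
Why: Activation of the acid as its acyl imidazolide followed by aminolysis is a standard Weinreb amide formation and involves no enolisable stereocentre.

Step 6
Reactants: 9 2,2,6-trimethyl-4H-1,3-dioxin-4-one
Product: 10 2,2-dimethyl-6-(2-oxopropyl)-4H-1,3-dioxin-4-one
Conditions: LiN(SiMe3)2 (2 equiv), THF, −78 °C; then AcCl (1 equiv), −78 °C; aq NH4Cl
Reagents that add atoms: acetyl chloride, CC(=O)Cl
Why: Kinetic deprotonation of the C6 methyl gives the lithium dienolate, which undergoes vinylogous Claisen-type C-acylation at its γ-carbon with acetyl chloride; the extra base covers the more acidic product.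

Step 7
Reactants: 10 2,2-dimethyl-6-(2-oxopropyl)-4H-1,3-dioxin-4-one; 8 (9R)-9-(benzyloxy)-N-methoxy-N-methyldodecanamide
Product: 12 6-[(12R)-12-(benzyloxy)-2,4-dioxopentadecyl]-2,2-dimethyl-4H-1,3-dioxin-4-one, via dilithium dienolate 11 (not isolated)
Conditions: LiN(i-Pr)2 (2 equiv per 10), THF, −78 °C; then 8, −78 to −40 °C; 1 M HCl quench; used promptly
Reagents that add atoms: none
Why: Double deprotonation of 10 (first the doubly activated CH2, then the methyl) gives a dianion whose last-formed terminal carbanion should be C-acylated by the Weinreb amide, a Claisen-type acylation of a 1,3-dicarbonyl dianion in which the chelated tetrahedral intermediate prevents over-addition.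

Step 8
Reactants: 1 (R)-1,2-epoxypentane; 13 6-bromohex-1-ene
Product: 15 (4R)-undec-10-en-4-ol, via hex-5-enylmagnesium bromide 14 (not isolated)
Conditions: 13, Mg, THF, rt; then CuI (10 mol%), 1, THF, −30 °C to 0 °C; H2O/aq NH4Cl
Reagents that add atoms: none
Why: The same copper-catalysed SN2 opening at the terminal epoxide carbon as in step 1 transfers the (R) configuration of 1 to C4 of 15 without touching the C–O bond.

Step 9
Reactants: 15 (4R)-undec-10-en-4-ol; 16 1,3-bis(benzyloxy)-5-bromobenzene
Product: 18 (4R)-11-[3,5-bis(benzyloxy)phenyl]undecan-4-ol (fragment B), via bis(9-BBN) adduct 17 (not isolated)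
Conditions: 9-BBN (2.2 equiv), THF, 0 °C to rt; then 16, Pd(dppf)Cl2 (5 mol%), 3 M aq NaOH, THF, 65 °C
Reagents that add atoms: none
Why: Anti-Markovnikov hydroboration of the terminal alkene (a second equivalent of 9-BBN is taken up by the hydroxyl as a borinate that the aqueous base hydrolyses again) gives a primary B-alkyl borane, which undergoes B-alkyl Suzuki–Miyaura coupling after oxidative addition of 16 to zerovalent palladium, leaving the carbinol centre untouched.

Step 10
Reactants: 12 6-[(12R)-12-(benzyloxy)-2,4-dioxopentadecyl]-2,2-dimethyl-4H-1,3-dioxin-4-one; 18 (4R)-11-[3,5-bis(benzyloxy)phenyl]undecan-4-ol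
Product: 22 (4R)-11-[3,5-bis(benzyloxy)phenyl]undecan-4-yl 6-[(8R)-8-(benzyloxy)undecyl]-2,4-dihydroxybenzoate (tribenzyl integracin B), via acylketene 19 (not isolated), via triketo ester 20 (not isolated), via aldol adduct 21 (not isolated)
Conditions: 12 (1.2 equiv), 18, PhMe, 110 °C; concentrate; K2CO3, i-PrOH/CH2Cl2, rt; then HCl in MeOH, rt
Reagents that add atoms: none
Why: At 110 °C the dioxinone of 12 should lose acetone by retro-[4+2] to give acylketene 19, and the only free hydroxyl present, the secondary carbinol of 18, adds to the unhindered ketene carbon to give 3,5,7-trioxo ester 20, so the ester C–O bond is made before the ortho-disubstituted arene exists. Carbonate then enolises C2 (between the ester and the C3 ketone), which attacks the C7 ketone in a 6-(enolendo)-exo-trig aldol to give 21, closing ring A through the C2–C7 bond (arene C1–C6); acid then drives loss of water and tautomerisation to the resorcylate. The closest known reaction type is dioxinone thermolysis with alcohol capture of the ketene, secondary alcohols included, followed by biomimetic aldol aromatisation of trioxoalkanoates. No stereocentre is created, since the two sp3 ring centres of 21 vanish on aromatisation, and both (R)-carbinols are preserved because only an O–H bond of 18 reacts and the other carbinol is a benzyl ether. The step needs O-acylation by a single nucleophile, secured by benzyl protection of the phenols and of the second carbinol, and C2–C7 aldol closure instead of pyranone formation or a C6-to-C1 Claisen closure that would expel fragment B, secured by keeping the carboxyl as an ester and using mild carbonate followed by acid. This fold of the chain fixes the hydroxyls at C2 and C4, the carboxyl at C1 and the alkyl chain at C6.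

Step 11
Reactants: 22 tribenzyl integracin B
Product: 23 integracin B
Conditions: H2 (1 atm), Pd/C (10%), EtOAc/EtOH, rt
Reagents that add atoms: none
Why: Hydrogenolysis over Pd/C cleaves the two aryl benzyl ethers and the secondary alkyl benzyl ether at their benzylic O–CH2 bonds, so the hindered ester, both arenes and both (R)-carbinol C–O bonds should remain intact.

**Compound list**

1 | (R)-1,2-epoxypentane, (2R)-2-propyloxirane | CCC[C@@H]1CO1 | starting material
2 | 8-bromooct-1-ene | C=CCCCCCCBr | starting material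
3 | oct-7-enylmagnesium bromide | C=CCCCCCC[Mg]Br | intermediate
4 | (4R)-tridec-12-en-4-ol | CCC[C@@H](O)CCCCCCCC=C | intermediate
5 | (4R)-4-(benzyloxy)tridec-12-ene | CCC[C@@H](OCc1ccccc1)CCCCCCCC=C | intermediate
6 | (9R)-9-(benzyloxy)dodecanal | CCC[C@@H](OCc1ccccc1)CCCCCCCC=O | intermediate
7 | (9R)-9-(benzyloxy)dodecanoic acid | CCC[C@@H](OCc1ccccc1)CCCCCCCC(=O)O | intermediate
8 | (9R)-9-(benzyloxy)-N-methoxy-N-methyldodecanamide | CCC[C@@H](OCc1ccccc1)CCCCCCCC(=O)N(C)OC | intermediate
9 | 2,2,6-trimethyl-4H-1,3-dioxin-4-one | CC1=CC(=O)OC(C)(C)O1 | starting material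
10 | 2,2-dimethyl-6-(2-oxopropyl)-4H-1,3-dioxin-4-one | CC(=O)CC1=CC(=O)OC(C)(C)O1 | intermediate
11 | dilithium dienolate of 10 (dianion at the CH2 and the methyl) | C=C(O[Li])C=C1C=C(O[Li])OC(C)(C)O1 | intermediate
12 | 6-[(12R)-12-(benzyloxy)-2,4-dioxopentadecyl]-2,2-dimethyl-4H-1,3-dioxin-4-one | CCC[C@@H](OCc1ccccc1)CCCCCCCC(=O)CC(=O)CC1=CC(=O)OC(C)(C)O1 | intermediate
13 | 6-bromohex-1-ene | C=CCCCCBr | starting material
14 | hex-5-enylmagnesium bromide | C=CCCCC[Mg]Br | intermediate
15 | (4R)-undec-10-en-4-ol | CCC[C@@H](O)CCCCCC=C | intermediate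
16 | 1,3-bis(benzyloxy)-5-bromobenzene | Brc1cc(OCc2ccccc2)cc(OCc2ccccc2)c1 | starting material
17 | bis(9-BBN) adduct of 15 (B-alkyl borane at C11, O-borinate at C4) | CCC[C@@H](OB1C2CCCC1CCC2)CCCCCCCB1C2CCCC1CCC2 | intermediate
18 | (4R)-11-[3,5-bis(benzyloxy)phenyl]undecan-4-ol (fragment B) | CCC[C@@H](O)CCCCCCCc1cc(OCc2ccccc2)cc(OCc2ccccc2)c1 | intermediate
19 | acylketene, (15R)-15-(benzyloxy)octadec-1-ene-1,3,5,7-tetrone | CCC[C@@H](OCc1ccccc1)CCCCCCCC(=O)CC(=O)CC(=O)C=C=O | intermediate
20 | (4R)-11-[3,5-bis(benzyloxy)phenyl]undecan-4-yl (15R)-15-(benzyloxy)-3,5,7-trioxooctadecanoate | CCC[C@@H](OCc1ccccc1)CCCCCCCC(=O)CC(=O)CC(=O)CC(=O)O[C@H](CCC)CCCCCCCc1cc(OCc2ccccc2)cc(OCc2ccccc2)c1 | intermediate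
21 | (4R)-11-[3,5-bis(benzyloxy)phenyl]undecan-4-yl 2-[(8R)-8-(benzyloxy)undecyl]-2-hydroxy-4,6-dioxocyclohexane-1-carboxylate (two transient ring centres, unassigned) | CCC[C@@H](OCc1ccccc1)CCCCCCCC1(O)CC(=O)CC(=O)C1C(=O)O[C@H](CCC)CCCCCCCc1cc(OCc2ccccc2)cc(OCc2ccccc2)c1 | intermediate
22 | (4R)-11-[3,5-bis(benzyloxy)phenyl]undecan-4-yl 6-[(8R)-8-(benzyloxy)undecyl]-2,4-dihydroxybenzoate (tribenzyl integracin B) | CCC[C@@H](OCc1ccccc1)CCCCCCCc1cc(O)cc(O)c1C(=O)O[C@H](CCC)CCCCCCCc1cc(OCc2ccccc2)cc(OCc2ccccc2)c1 | intermediate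
23 | integracin B, (4R)-11-(3,5-dihydroxyphenyl)undecan-4-yl 2,4-dihydroxy-6-[(8R)-8-hydroxyundecyl]benzoate | CCC[C@@H](O)CCCCCCCc1cc(O)cc(O)c1C(=O)O[C@H](CCC)CCCCCCCc1cc(O)cc(O)c1 | target

**Step count and risks**

Total steps: 11. Longest linear sequence: 8 steps (steps 1, 2, 3, 4, 5, 7, 10, 11).

Steps most likely to fail:

1. Step 10. Capture of the acylketene by the hindered secondary alcohol may be slower than ketene self-condensation or intramolecular O-cyclisation to a pyranone, and at the base stage the trioxo ester may close by Claisen attack on the ester with loss of fragment B. The fallback builds ring A first and makes the ester by transacylation. It sets out from 12 and 18. Treatment of 12 with Et3N in CH2Cl2 should aromatise it with the dioxinone ring retained, giving 5-[(8R)-8-(benzyloxy)undecyl]-7-hydroxy-2,2-dimethyl-4H-1,3-benzodioxin-4-one F1. Benzylation of its phenol (BnBr, K2CO3, acetone) should give 7-(benzyloxy)-5-[(8R)-8-(benzyloxy)undecyl]-2,2-dimethyl-4H-1,3-benzodioxin-4-one F2. Alcohol 18 with NaN(SiMe3)2 in THF should then open the benzodioxinone at its carbonyl, with retention at the carbinol, to give (4R)-11-[3,5-bis(benzyloxy)phenyl]undecan-4-yl 4-(benzyloxy)-6-[(8R)-8-(benzyloxy)undecyl]-2-hydroxybenzoate F3. Hydrogenolysis under the conditions of step 11 returns the route at 23.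

2. Step 7. The dianion may be acylated at oxygen, or be quenched by proton transfer from the enolisable Weinreb amide, and the diketo-dioxinone may cyclise or decompose during isolation. The fallback replaces the Claisen acylation by aldol addition and oxidation, and it also omits steps 4 and 5. It sets out from aldehyde 6 and keto-dioxinone 10. Dianion 11, generated as in step 7, should add to 6 at −78 °C to give 6-[(12R)-12-(benzyloxy)-4-hydroxy-2-oxopentadecyl]-2,2-dimethyl-4H-1,3-dioxin-4-one F4 as a mixture of epimers at the new carbinol. Oxidation with Dess–Martin periodinane (1.1 equiv, CH2Cl2, 0 °C) returns the route at 12.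

3. Step 9. The free hydroxyl consumes B–H and may leave hydroboration incomplete, slow transmetallation may lead to reduction or homocoupling of the aryl bromide, and cyclised Grignard isomer carried over from step 8 lowers the purity of 15. The fallback forms the aryl–alkyl bond on a partner without a hydroxyl and makes the carbinol last. It sets out from 13 and 16. Hydroboration of 13 with 9-BBN should give 9-(6-bromohexyl)-9-borabicyclo[3.3.1]nonane F5. Coupling with 16 (Pd(dppf)Cl2, K3PO4, DMF/THF/H2O, 50 °C), where the aryl bromide reacts and the primary alkyl bromide should not, gives 1,3-bis(benzyloxy)-5-(6-bromohexyl)benzene F6. Magnesium in THF converts it into {6-[3,5-bis(benzyloxy)phenyl]hexyl}magnesium bromide F7, and CuI-catalysed opening of epoxide 1 as in step 8 returns the route at 18.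

**Further compounds**

F1 | step 10 | 5-[(8R)-8-(benzyloxy)undecyl]-7-hydroxy-2,2-dimethyl-4H-1,3-benzodioxin-4-one | CCC[C@@H](OCc1ccccc1)CCCCCCCc1cc(O)cc2OC(C)(C)OC(=O)c12
F2 | step 10 | 7-(benzyloxy)-5-[(8R)-8-(benzyloxy)undecyl]-2,2-dimethyl-4H-1,3-benzodioxin-4-one | CCC[C@@H](OCc1ccccc1)CCCCCCCc1cc(OCc3ccccc3)cc2OC(C)(C)OC(=O)c12
F3 | step 10 | (4R)-11-[3,5-bis(benzyloxy)phenyl]undecan-4-yl 4-(benzyloxy)-6-[(8R)-8-(benzyloxy)undecyl]-2-hydroxybenzoate | CCC[C@@H](OCc1ccccc1)CCCCCCCc1cc(OCc2ccccc2)cc(O)c1C(=O)O[C@H](CCC)CCCCCCCc1cc(OCc2ccccc2)cc(OCc2ccccc2)c1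
F4 | step 7 | 6-[(12R)-12-(benzyloxy)-4-hydroxy-2-oxopentadecyl]-2,2-dimethyl-4H-1,3-dioxin-4-one | CCC[C@@H](OCc1ccccc1)CCCCCCCC(O)CC(=O)CC1=CC(=O)OC(C)(C)O1
F5 | step 9 | 9-(6-bromohexyl)-9-borabicyclo[3.3.1]nonane | BrCCCCCCB1C2CCCC1CCC2
F6 | step 9 | 1,3-bis(benzyloxy)-5-(6-bromohexyl)benzene | BrCCCCCCc1cc(OCc2ccccc2)cc(OCc2ccccc2)c1
F7 | step 9 | {6-[3,5-bis(benzyloxy)phenyl]hexyl}magnesium bromide | Br[Mg]CCCCCCc1cc(OCc2ccccc2)cc(OCc2ccccc2)c1
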